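The vessel is closed, stirred and held at one temperature, and the three recipes differ in that temperature.

the same everywhere: free monomer 1.7 M; initiator 8.5 mM; time 2.0 h
- east: temperature 135 °C
- south: temperature 85 °C
- north-east: temperature 110 °C

    free monomer + initiator → living end + monomer in chains (k1 = 0.100 /M/h, Ea1 = 79.0 kJ/mol)
    free monomer + living end → monomer in chains + living end, rate k2*[living end]*[free monomer] (k2 = 26.3 /M/h, Ea2 = 67.0 kJ/mol)
    free monomer + monomer in chains ⇌ idle adduct, settled at all times (K3 = 1.70 /M, ΔH3 = 21.0 kJ/mol)
    initiator + monomer in chains ⇌ idle complex (K4 = 11 /M, k4 = 0.843 /M/h, Ea4 = 77.0 kJ/mol, ΔH4 = 2.00 kJ/mol)
    free monomer + monomer in chains → side product (k5 = 0.146 /M/h, Ea5 = 96.0 kJ/mol)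
    (constants at 110 °C)

- percent here means free monomer units held: one idle adduct or side product counts as two
- what is said of monomer in chains includes idle adduct and idle complex
- all constants are for 110 °C and move with temperature by the activation energies and enthalpies
- in an amount of monomer in chains, one idle adduct counts as one monomer in chains

- the flask with the highest amount of monomer in chains, in percent of the free monomer charged ("all alike" if they lie within 1.5 percentage points) (east / south / north-east / all alike)
- final monomer in chains, as a percentage of the free monomer charged, in east
- final monomer in chains, as a percentage of the free monomer charged, in south
- final monomer in chains, as a percentage of the free monomer charged, in north-east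

Free monomer stands far above initiator, so the first step is pseudo-first-order in initiator, with a constant of 0.170 /h in north-east, where the constants apply as given. Initiator then falls to 71.2% of its charge by the end of the time, and living end is whatever initiator has been spent. But each living end keeps adding free monomer through the second step, so the time integral of living end matters, not its final level. That integral of the exponential, times the second rate constant, gives 0.0681 for north-east. This growth number, the logarithm of the fall of free monomer through chain growth, is the quantity to carry.

A first round leaves 93.4% of the free monomer. But the third step parks chain units with free monomer, and with that first answer put back, the parked share of chains is 0.730. Each unit entering chains therefore costs more than one free monomer, so a second round leaves 88.9% and puts 6.42% in chains, with the fifth step left out.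

While little initiator is spent, the growth number goes as the product of the first two rate constants, so both activation energies lift it. East reaches 0.798, larger than in north-east. That is no longer a small number, so this reckoning puts east ahead and commits to no figure there.

The forecast names east, with 33% there, 0.34% in south and 6% in north-east, a little below the reckoned figure. Its ground: “Initiation is slow, so the living-end concentration builds roughly linearly”.

The simulation gives east at 32.3%, with 0.330% in south and 6.15% in north-east. North-east keeps 89% of its free monomer, against 88.9% from the second round. In south, a growth number of 0.00304 and a parked share of 0.645 leave 99.5%, and the flask holds 99.5%. East's figure of 32.3% is held down in part by the fifth step together with the hour of the reading: with the fifth step struck out, east reaches 41.0%, and as it stands, read at 20.0 h, east holds 39.5%.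

The numbers of this flask belong to no real substance; the rest is arithmetic.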